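## Retrosynthetic overview
1. The C9 tiglate and C8 acetate come from the 8α,9α-diol, acylating the equatorial 8-OH first. The diol and the C2 ketone come from an acetonide and a silyl enol ether, both released by one acid treatment.
2. C6H2 comes from C6-OH by radical deoxygenation. This alcohol is the direct product of the key step.
3. Key step, both carbocycles in one flask. Ring A forms by a Diels–Alder reaction of tiglaldehyde with a 2-silyloxydiene (bonds C3–C4 and C5–C10). Ring B then forms by a carbonyl-ene closure (bond C6–C7), which also creates the isopropenyl group.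
4. The silyloxydiene comes from a methyl enone, then a cis-dioxolane aldehyde, then diacetone-D-mannose, using two Wittig reactions and one glycol cleavage. Mannose C2 and C3 become C8 and C9.
5. Ring order is A then B in the same operation. C4, C5, C10 and C7 are set there; C8 and C9 come from the sugar.

Assumption: eremophilane numbering is used (ring A = C1–C5 and C10, ring B = C5–C10) and β is the face of the C5 methyl. The SMILES then reads 4β-Me, 5β-Me, 10β-H (cis-decalin), 7β-isopropenyl, 8α-OAc, 9α-O-(E)-2-methylbut-2-enoyl (tiglate) and a C2 ketone, i.e. 4S,5R,7R,8R,9S,10S.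

## Route

Step 1
Reactants: 1 2,3:5,6-di-O-isopropylidene-α-D-mannofuranose; 2 isopropyltriphenylphosphonium iodide
Product: 3 (R)-[(4R)-2,2-dimethyl-1,3-dioxolan-4-yl][(4S,5R)-2,2-dimethyl-5-(2-methylprop-1-enyl)-1,3-dioxolan-4-yl]methanol
Conditions: 2 (3 equiv), n-BuLi (2.9 equiv), THF, 0 °C; then 1, 0 °C → rt
Reagents that add atoms: isopropyltriphenylphosphonium iodide 2, CC(C)[P+](c1ccccc1)(c1ccccc1)c1ccccc1.[I-]
Why: Wittig olefination of the open hydroxy-aldehyde form of the lactol by the non-stabilised ylide (the excess also deprotonates the OH groups); no stereocentre is made, and mannose C2/C3 (future C8/C9, cis on the dioxolane) are carried over unchanged.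

Step 2
Reactants: 3 alkenol from step 1; 4 1-(triphenylphosphoranylidene)propan-2-one
Product: 7 (E)-4-[(4S,5R)-2,2-dimethyl-5-(2-methylprop-1-enyl)-1,3-dioxolan-4-yl]but-3-en-2-one, via triol 5 (not isolated), via dioxolane carbaldehyde 6 (not isolated)
Conditions: H5IO6 (2.5 equiv), EtOAc, 0 °C → rt; filter through NaHCO3/Na2SO4 into 4 (1.3 equiv), CH2Cl2, rt
Reagents that add atoms: 1-(triphenylphosphoranylidene)propan-2-one 4, CC(=O)C=P(c1ccccc1)(c1ccccc1)c1ccccc1
Why: periodic acid hydrolyses the more exposed terminal acetonide and then cleaves the 4,5,6-triol (Malaprade glycol cleavage) down to the C4 aldehyde, which is trapped at once by the stabilised ylide (E-selective Wittig reaction), so the epimerisable cis-aldehyde is never stored; no new stereocentre.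

Step 3
Reactants: 7 enone
Product: 8 triisopropyl({(3E)-4-[(4S,5R)-2,2-dimethyl-5-(2-methylprop-1-enyl)-1,3-dioxolan-4-yl]buta-1,3-dien-2-yl}oxy)silane
Conditions: TIPSOTf (1.2 equiv), Et3N (2 equiv), CH2Cl2, 0 °C
Reagents that add atoms: triisopropylsilyl trifluoromethanesulfonate, CC(C)[Si](C(C)C)(C(C)C)OS(=O)(=O)C(F)(F)F
Why: soft enolisation (O-silylation, then kinetic deprotonation of the methyl group by Et3N) gives the cross-conjugated 2-silyloxydiene; no stereocentre is touched.

Step 4 (key step)
Reactants: 8 silyloxydiene; 9 (E)-2-methylbut-2-enal (tiglaldehyde)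
Product: 11 6α-hydroxy-8α,9α-isopropylidenedioxy-2-triisopropylsilyloxy-10βH-eremophila-1,11-diene, via Diels-Alder aldehyde 10 (not isolated)
Conditions: 9 (2 equiv), Me2AlCl (2.5 equiv), CH2Cl2, −78 → −20 °C, then 0 °C → rt; quench Et3N, aq. NaHCO3
Reagents that add atoms: (E)-2-methylbut-2-enal 9, C/C=C(\C)C=O
Why: Proposed new method: one Lewis acid drives two known reaction types in sequence, first an endo, regiochemically matched Diels–Alder reaction (nucleophilic C3 bonds to the β-carbon C4 and C10 to C5, the E geometry of 9 makes the two methyls cis, the endo formyl makes C6 cis to C9 and so fixes the cis ring fusion, and the diene reacts anti to the bulky C8 arm with H9 in the crowded inside position beside the formyl–aluminium complex and O9 outside, giving 10β-H), then on warming an intramolecular carbonyl-ene closure of the citronellal-to-isopulegol kind through a chair in which H8 eclipses the alkene (A(1,3) strain), which puts the new isopropenyl group equatorial and trans to O8 (7β) and the 6-OH equatorial (α); the closest known reaction types are Me2AlCl-promoted Diels–Alder reactions of enals with 2-silyloxydienes and Me2AlCl-promoted ene cyclisations of unsaturated aldehydes, and Me2AlCl also scavenges protons, so the silyl enol ether and the acetonide should survive.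

Step 5
Reactants: 11 decalinol
Product: 13 O-(6α-eremophiladienyl) S-methyl dithiocarbonate of 11, via sodium xanthate 12 (not isolated)
Conditions: NaH (2 equiv), THF, 0 °C; CS2 (5 equiv), rt; MeI (5 equiv), rt
Reagents that add atoms: carbon disulfide, S=C=S; iodomethane, CI
Why: xanthate formation (first half of the Barton–McCombie deoxygenation) works because the small CS2 reaches even this neopentyl alkoxide and the ketone is still masked as a base-stable silyl enol ether; no stereocentre changes.

Step 6
Reactants: 13 xanthate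
Product: 14 8α,9α-isopropylidenedioxy-2-triisopropylsilyloxy-10βH-eremophila-1,11-diene
Conditions: Bu3SnH (2 equiv), AIBN (2,2'-azobis(2-methylpropionitrile), 0.2 equiv), toluene, 85 °C
Reagents that add atoms: none
Why: Barton–McCombie radical deoxygenation, in which the stannyl radical adds to C=S and the secondary C6 radical takes hydrogen from concentrated Bu3SnH faster than it can attack the isopropenyl group; only the unwanted C6 stereocentre is erased.

Step 7
Reactants: 14 silyl enol ether acetonide
Product: 16 8α,9α-dihydroxy-10βH-eremophil-11-en-2-one, via keto acetonide 15 (not isolated)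
Conditions: 1 M aq. HCl/THF (1:3), rt
Reagents that add atoms: none
Why: acid hydrolysis protonates the silyl enol ether at C1 (a CH2, so no stereocentre) to free the C2 ketone and then cleaves the acetonide; C4 and C10 are β to the ketone and cannot epimerise, and the isopropenyl group tolerates dilute acid at rt.

Step 8
Reactants: 16 keto diol
Product: 17 8α-acetoxy-9α-hydroxy-10βH-eremophil-11-en-2-one
Conditions: Ac2O (1.1 equiv), pyridine, CH2Cl2, −20 → 0 °C
Reagents that add atoms: acetic anhydride, CC(=O)OC(C)=O
Why: sterically controlled kinetic acylation, because in the chair with the isopropenyl group equatorial the 8-OH is equatorial whereas the 9-OH is axial and syn-axial to C4, so one equivalent of Ac2O takes 8-OH; no stereocentre changes.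

Step 9
Reactants: 17 monoacetate; 18 (E)-2-methylbut-2-enoyl chloride (tigloyl chloride)
Product: 19 8α-acetoxy-9α-[(E)-2-methylbut-2-enoyloxy]-10βH-eremophil-11-en-2-one (CNP0204573.1)
Conditions: 18 (3 equiv), 4-(dimethylamino)pyridine (0.3 equiv), pyridine, CH2Cl2, 0 → 40 °C
Reagents that add atoms: (E)-2-methylbut-2-enoyl chloride 18, C/C=C(\C)C(=O)Cl
Why: nucleophilic-catalysis acylation (acylpyridinium from the acid chloride) of the remaining axial 9-OH; the E (tiglate) geometry is the stable one and is kept, Et3N is avoided to prevent vinylketene deconjugation, and no stereocentre changes.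

## Compound list
1 | 2,3:5,6-di-O-isopropylidene-α-D-mannofuranose | O[C@H]1O[C@H]([C@H]2COC(C)(C)O2)[C@@H]2OC(C)(C)O[C@@H]21 | starting material
2 | isopropyltriphenylphosphonium iodide | CC(C)[P+](c1ccccc1)(c1ccccc1)c1ccccc1.[I-] | starting material
3 | open-chain alkenol, 2,3- and 5,6-acetonides, free 4-OH, C1 = CH=CMe2 | CC(C)=C[C@H]1OC(C)(C)O[C@H]1[C@H](O)[C@H]1COC(C)(C)O1 | intermediate
4 | 1-(triphenylphosphoranylidene)propan-2-one | CC(=O)C=P(c1ccccc1)(c1ccccc1)c1ccccc1 | starting material
5 | 4,5,6-triol (terminal acetonide removed) | CC(C)=C[C@H]1OC(C)(C)O[C@H]1[C@H](O)[C@H](O)CO | intermediate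
6 | (4R,5R)-2,2-dimethyl-5-(2-methylprop-1-enyl)-1,3-dioxolane-4-carbaldehyde (cis) | CC(C)=C[C@H]1OC(C)(C)O[C@H]1C=O | intermediate
7 | (E)-4-[(4S,5R)-2,2-dimethyl-5-(2-methylprop-1-enyl)-1,3-dioxolan-4-yl]but-3-en-2-one | CC(C)=C[C@H]1OC(C)(C)O[C@H]1/C=C/C(C)=O | intermediate
8 | 2-triisopropylsilyloxy-(3E)-diene of 7 | CC(C)=C[C@H]1OC(C)(C)O[C@H]1/C=C/C(=C)O[Si](C(C)C)(C(C)C)C(C)C | intermediate
9 | (E)-2-methylbut-2-enal (tiglaldehyde) | C/C=C(\C)C=O | starting material
10 | (1R,2S,6S)-2-[(4S,5R)-2,2-dimethyl-5-(2-methylprop-1-enyl)-1,3-dioxolan-4-yl]-1,6-dimethyl-4-(triisopropylsilyloxy)cyclohex-3-ene-1-carbaldehyde (CHO cis to the dioxolanyl arm, both methyls on the other face) | O=C[C@@]1(C)[C@H](C=C(O[Si](C(C)C)(C(C)C)C(C)C)C[C@@H]1C)[C@@H]1OC(C)(C)O[C@@H]1C=C(C)C | intermediate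
11 | 6α-hydroxy-8α,9α-isopropylidenedioxy-2-triisopropylsilyloxy-10βH-eremophila-1,11-diene (4β-Me, 5β-Me, 7β-isopropenyl) | C=C(C)[C@H]1[C@H](O)[C@@]2(C)[C@H](C=C(O[Si](C(C)C)(C(C)C)C(C)C)C[C@@H]2C)[C@@H]2OC(C)(C)O[C@H]12 | intermediate
12 | sodium O-alkyl dithiocarbonate of 11 | C=C(C)[C@H]1[C@H](OC(=S)[S-])[C@@]2(C)[C@H](C=C(O[Si](C(C)C)(C(C)C)C(C)C)C[C@@H]2C)[C@@H]2OC(C)(C)O[C@H]12.[Na+] | intermediate
13 | S-methyl xanthate of 11 | C=C(C)[C@H]1[C@H](OC(=S)SC)[C@@]2(C)[C@H](C=C(O[Si](C(C)C)(C(C)C)C(C)C)C[C@@H]2C)[C@@H]2OC(C)(C)O[C@H]12 | intermediate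
14 | 8α,9α-isopropylidenedioxy-2-triisopropylsilyloxy-10βH-eremophila-1,11-diene | C=C(C)[C@H]1C[C@@]2(C)[C@H](C=C(O[Si](C(C)C)(C(C)C)C(C)C)C[C@@H]2C)[C@@H]2OC(C)(C)O[C@H]12 | intermediate
15 | 8α,9α-isopropylidenedioxy-10βH-eremophil-11-en-2-one | C=C(C)[C@H]1C[C@@]2(C)[C@H](CC(=O)C[C@@H]2C)[C@@H]2OC(C)(C)O[C@H]12 | intermediate
16 | 8α,9α-dihydroxy-10βH-eremophil-11-en-2-one | C=C(C)[C@H]1C[C@@]2(C)[C@H](CC(=O)C[C@@H]2C)[C@H](O)[C@@H]1O | intermediate
17 | 8α-acetoxy-9α-hydroxy-10βH-eremophil-11-en-2-one | C=C(C)[C@H]1C[C@@]2(C)[C@H](CC(=O)C[C@@H]2C)[C@H](O)[C@@H]1OC(C)=O | intermediate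
18 | (E)-2-methylbut-2-enoyl chloride (tigloyl chloride) | C/C=C(\C)C(=O)Cl | starting material
19 | CNP0204573.1, (4S,5R,7R,8R,9S,10S)-8-acetoxy-2-oxoeremophil-11-en-9-yl (E)-2-methylbut-2-enoate | C=C(C)[C@H]1C[C@@]2(C)[C@H](CC(=O)C[C@@H]2C)[C@H](OC(=O)/C(C)=C/C)[C@@H]1OC(C)=O | target

## Step count and risks
Total steps: 9. Longest linear sequence: 9 (from 1).

**Step 4 (Diels–Alder/carbonyl-ene domino).** Three things can go wrong: the wrong diene face may react, the silyloxydiene may divert into Mukaiyama aldol or Michael adducts, and the allylic C8–O bond may ionise. The fallback sets out from 8 and 9 and comes back at 11. It hands stereocontrol from the substrate to a catalyst and uses a relay of two promoters in the same flask. Ring A is made with 20 mol % of the salt from (R)-3,3-diphenyl-1-(2-methylphenyl)tetrahydro-1H,3H-pyrrolo[1,2-c][1,3,2]oxazaborole and HN(SO2CF3)2 in CH2Cl2 at −78 to −40 °C. This enantiomer is chosen by the formyl C–H···O model to expose the Si face at C5 of 9; its antipode is equally available. Aldehyde 10 is then closed to ring B by adding the mild, non-ionising ZnBr2 at 0 °C, as in the isopulegol process. No compound outside the list is made (F0).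

**Step 6 (radical deoxygenation next to a quaternary carbon).** The risks are Chugaev elimination of the hindered xanthate on heating and a 1,2-vinyl shift of the C6 radical. The fallback sets out from 11 and comes back at 14, bypassing 12 and 13. The alkoxide of 11 (n-BuLi, THF) is acylated with 4-methylbenzoyl chloride to give the 6α-(4-methylbenzoate) F1. This ester is cleaved by electron transfer with SmI2/HMPA in refluxing THF (divalent samarium, Markó–Lam deoxygenation). There the radical is intercepted quickly and no thiocarbonyl group or tin hydride is needed.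

**Step 9 (acylation of the axial, syn-axially hindered 9-OH beside an acetate).** The risk is 8→9 acetyl migration followed by tigloylation of the freed equatorial OH, which would give the transposed diester. The fallback sets out from 16 and comes back at 19, bypassing 17.
- The equatorial 8-OH is first blocked with a group that does not migrate (TESCl, imidazole, CH2Cl2, −20 °C), giving the 8-O-triethylsilyl ether F2.
- The 9-OH is then esterified under forcing Yamaguchi conditions (tiglic acid, 2,4,6-trichlorobenzoyl chloride, Et3N, 4-(dimethylamino)pyridine, toluene, 80 °C), giving the 8-O-triethylsilyl 9-tiglate F3.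
- HF·pyridine in THF at 0 °C, acidic so that acyl migration is slow, gives the 8-hydroxy 9-tiglate F4.
- Ac2O/pyridine acetylates the unhindered 8-OH at once and gives 19.

## Further compounds
F0 | step 4 | none | none
F1 | step 6 | 8α,9α-isopropylidenedioxy-2-triisopropylsilyloxy-10βH-eremophila-1,11-dien-6α-yl 4-methylbenzoate | C=C(C)[C@H]1[C@H](OC(=O)c3ccc(C)cc3)[C@@]2(C)[C@H](C=C(O[Si](C(C)C)(C(C)C)C(C)C)C[C@@H]2C)[C@@H]2OC(C)(C)O[C@H]12
F2 | step 9 | 9α-hydroxy-8α-triethylsilyloxy-10βH-eremophil-11-en-2-one | C=C(C)[C@H]1C[C@@]2(C)[C@H](CC(=O)C[C@@H]2C)[C@H](O)[C@@H]1O[Si](CC)(CC)CC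
F3 | step 9 | 9α-[(E)-2-methylbut-2-enoyloxy]-8α-triethylsilyloxy-10βH-eremophil-11-en-2-one | C=C(C)[C@H]1C[C@@]2(C)[C@H](CC(=O)C[C@@H]2C)[C@H](OC(=O)/C(C)=C/C)[C@@H]1O[Si](CC)(CC)CC
F4 | step 9 | 8α-hydroxy-9α-[(E)-2-methylbut-2-enoyloxy]-10βH-eremophil-11-en-2-one | C=C(C)[C@H]1C[C@@]2(C)[C@H](CC(=O)C[C@@H]2C)[C@H](OC(=O)/C(C)=C/C)[C@@H]1O
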